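**Retrosynthetic overview**

1. Hedyotol C is a medioresinol-type furofuran with an erythro guaiacylglycerol unit on the syringyl O4. The side chain is cut last at C7''–C8'': Evans syn-aldol of an aryloxyacetyl imide built on the free syringyl phenol, then Mitsunobu inversion at C7''.
2. The guaiacyl oxolane (C2–O3–C4–C5–C1) is opened at C2–O3 to a benzylic 1,4-diol, and further to an aryllithium plus the bicyclic lactone 11, whose carbonyl carbon is C2.
3. The syringyl oxolane (C1–C8–O7–C6–C5) is not closed from a chain. It is the cyclopropane C1–C5–C6 of lactone 7, expanded by C8 and O7 of formaldehyde (formal [3+2], step 5); the activating ester is then removed.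
4. Enabling feature: in 7 the cyclopropane bond C1–C6 is a push–pull bond. C6 carries the 4-alkoxy-3,5-dimethoxyphenyl donor, C1 carries the geminal lactone C2=O and CO2Me acceptors (a chelating 1,3-dicarbonyl), and the cis-fused lactone holds C1 and C6 on one face.
5. Lactone 7 comes from O-allylsinapaldehyde and bromomalonate by an organocatalytic Michael–alkylation (sets C5) and reduction/lactonisation. Ring order: cyclopropane, γ-lactone, syringyl oxolane (ring expansion), guaiacyl oxolane.

Key step: step 5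

Remark on numbering: bicyclic compounds are numbered as 3,7-dioxabicyclo[3.3.0]octanes (C1 and C5 ring-fusion carbons, C2 the lactone carbonyl that later carries the guaiacyl group, O3, C4, C6 the syringyl-type carbon, O7, C8). Cyclopropane 7 is numbered as a 3-oxabicyclo[3.1.0]hexane with the same C1, C2, O3, C4, C5 and C6.

Assumption: the organocatalytic step is taken to follow the usual sense for cinnamaldehydes with the (S)-diarylprolinol silyl ether (attack on the face away from the CPh2OTMS group), which gives the (2R,3S) series drawn; the mirror-image catalyst would be used if the opposite sense were found.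

Step 1
Reactants: 1 syringaldehyde (4-hydroxy-3,5-dimethoxybenzaldehyde)
Product: 2 4-(allyloxy)-3,5-dimethoxybenzaldehyde
Conditions: allyl bromide, K2CO3, DMF, 50 °C
Reagents that add atoms: allyl bromide, C=CCBr
Why: Williamson etherification of the acidic phenol; the allyl ether should survive every step up to 16 and later leave under Pd(PPh3)4 without touching the benzyl ethers.

Step 2
Reactants: 2 4-(allyloxy)-3,5-dimethoxybenzaldehyde
Product: 3 (E)-3-[4-(allyloxy)-3,5-dimethoxyphenyl]prop-2-enal
Conditions: Ph3P=CHCHO (1.1 equiv), toluene, 90 °C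
Reagents that add atoms: (triphenylphosphoranylidene)acetaldehyde, O=CC=P(c1ccccc1)(c1ccccc1)c1ccccc1
Why: Wittig olefination with a stabilised ylide, which should give the E-enal.

Step 3
Reactants: 3 (E)-3-[4-(allyloxy)-3,5-dimethoxyphenyl]prop-2-enal; 4 dimethyl 2-bromomalonate
Product: 5 dimethyl (2R,3S)-2-formyl-3-[4-(allyloxy)-3,5-dimethoxyphenyl]cyclopropane-1,1-dicarboxylate (formyl and aryl trans)
Conditions: (S)-α,α-diphenylprolinol trimethylsilyl ether (20 mol%), 2,6-lutidine (1.1 equiv), CH2Cl2, 0 °C → rt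
Reagents that add atoms: none
Why: Michael-initiated ring closure under iminium–enamine organocatalysis, in which the CPh2OTMS group shields one face of the s-trans E-iminium ion so that the bromomalonate carbanion should add to the open face of the aryl-bearing carbon (S) and the enamine then displaces bromide (3-exo-tet), which sets the formyl-bearing carbon (R) trans to the aryl group.

Step 4
Reactants: 5 dimethyl (2R,3S)-2-formyl-3-[4-(allyloxy)-3,5-dimethoxyphenyl]cyclopropane-1,1-dicarboxylate
Product: 7 methyl (1S,5R,6S)-6-[4-(allyloxy)-3,5-dimethoxyphenyl]-2-oxo-3-oxabicyclo[3.1.0]hexane-1-carboxylate, via hydroxymethyl diester 6 (not isolated)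
Conditions: NaBH4, MeOH, 0 °C → rt
Reagents that add atoms: none
Why: chemoselective borohydride reduction of the aldehyde, after which the hydroxymethyl group can reach only the ester cis to it and lactonises (5-exo-trig acyl substitution), which differentiates the two esters and makes C1 a stereocentre without any new selection.

Step 5
Reactants: 7 methyl (1S,5R,6S)-6-[4-(allyloxy)-3,5-dimethoxyphenyl]-2-oxo-3-oxabicyclo[3.1.0]hexane-1-carboxylate
Product: 10 methyl (1R,5R,6S)-6-[4-(allyloxy)-3,5-dimethoxyphenyl]-2-oxo-3,7-dioxabicyclo[3.3.0]octane-1-carboxylate, via iodo magnesium enolate 8 (not isolated), via hydroxymethyl iodide 9 (not isolated)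
Conditions: MgI2 (0.5 equiv), paraformaldehyde (5 equiv), THF, 50 °C
Reagents that add atoms: formaldehyde (set free from paraformaldehyde), C=O
Why: Proposed new method: MgI2 chelates the two geminal carbonyls on C1, iodide opens the push–pull C1–C6 bond at the benzylic carbon C6 with inversion, the magnesium enolate is hydroxymethylated at C1 by formaldehyde, and the new alkoxide displaces the benzylic iodide, so that C8 and O7 are inserted into the three-membered ring and the oxolane C1–C8–O7–C6–C5 results; the closest known reaction types are the Lewis-acid formal [3+2] cycloaddition of 2-arylcyclopropane-1,1-diesters with aldehydes and the MgI2-relayed ring expansion of acceptor cyclopropanes with imines, neither shown with formaldehyde on a lactone-fused cyclopropane. The only ring closed is this oxolane, by a 5-exo-tet O-alkylation at C6 (SN2 on the benzylic iodide, or capture of the corresponding 4-alkoxybenzyl cation from the same side). C1 becomes quaternary with C8 cis to the C5–C6 bond, because only the hydroxymethyl epimer cis to the iodobenzyl arm can close the cis-fused bicycle and hydroxymethylation of the malonate-type enolate is reversible. C6 is formed with net retention (double inversion), which places the aryl group exo, trans to C4; a cationic closure should give the same result, because allylic 1,3-strain keeps C5–H eclipsed with the aryl group while O7 arrives from the C1 side, and C5 from step 3 is untouched. The step needs C–C bond formation at C1 before C–O bond formation at C6 (direct attack of the aldehyde oxygen on C6 from the face away from C1 would give the endo-aryl epimer); this order is secured by formaldehyde being the weakest oxygen nucleophile and strongest carbon electrophile among aldehydes, by the soft iodide and by the chelated enolate, and the site of ring opening is secured by the aryl donor on C6 alone.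

Step 6
Reactants: 10 methyl (1R,5R,6S)-6-[4-(allyloxy)-3,5-dimethoxyphenyl]-2-oxo-3,7-dioxabicyclo[3.3.0]octane-1-carboxylate
Product: 11 (1R,5R,6S)-6-[4-(allyloxy)-3,5-dimethoxyphenyl]-3,7-dioxabicyclo[3.3.0]octan-2-one
Conditions: LiCl, DMSO–H2O, 130 °C
Reagents that add atoms: none
Why: Krapcho dealkoxycarbonylation (chloride attacks the ester methyl group and the malonate-type carboxylate loses CO2), in which protonation of the lactone enolate at C1 can give only the cis-fused bicycle, so C1 (R) follows from C5.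

Step 7
Reactants: 11 (1R,5R,6S)-6-[4-(allyloxy)-3,5-dimethoxyphenyl]-3,7-dioxabicyclo[3.3.0]octan-2-one; 12 1-(benzyloxy)-4-bromo-2-methoxybenzene
Product: 15 [(3R,4R,5S)-5-[4-(allyloxy)-3,5-dimethoxyphenyl]-4-(hydroxymethyl)oxolan-3-yl][4-(benzyloxy)-3-methoxyphenyl]methanol (both carbinol epimers), via aryllithium 13 (not isolated), via keto alkoxide 14 (not isolated)
Conditions: 12, n-BuLi, THF, −78 °C; then 11, −78 °C; then MeOH, NaBH4, −78 → 0 °C
Reagents that add atoms: none
Why: bromine–lithium exchange and single addition of the aryllithium to the lactone (the lithium hemiketalate, in equilibrium with 14, should hold at −78 °C), then borohydride reduction of the ketone form; C1 should keep its configuration at low temperature, and the carbinol epimers need no control because step 8 passes through the benzylic cation.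

Step 8
Reactants: 15 [(3R,4R,5S)-5-[4-(allyloxy)-3,5-dimethoxyphenyl]-4-(hydroxymethyl)oxolan-3-yl][4-(benzyloxy)-3-methoxyphenyl]methanol
Product: 16 (1R,2S,5R,6S)-6-[4-(allyloxy)-3,5-dimethoxyphenyl]-2-[4-(benzyloxy)-3-methoxyphenyl]-3,7-dioxabicyclo[3.3.0]octane
Conditions: camphor-10-sulfonic acid (10 mol%), CH2Cl2, 0 °C
Reagents that add atoms: none
Why: acid-catalysed SN1 cyclodehydration, in which the 4-benzyloxy-3-methoxybenzyl cation at C2 is captured by the C4 hydroxyl to close the oxolane C2–O3–C4–C5–C1, and C2 (S) should be set by a transition state with C1–H eclipsing the aryl group (allylic 1,3-strain) and O3 arriving from the C5 side, which places the aryl group exo, trans to C8, from either carbinol epimer.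

Step 9
Reactants: 16 (1R,2S,5R,6S)-6-[4-(allyloxy)-3,5-dimethoxyphenyl]-2-[4-(benzyloxy)-3-methoxyphenyl]-3,7-dioxabicyclo[3.3.0]octane
Product: 17 4-[(1R,2S,5R,6S)-6-[4-(benzyloxy)-3-methoxyphenyl]-3,7-dioxabicyclo[3.3.0]octan-2-yl]-2,6-dimethoxyphenol (guaiacyl O-benzyl medioresinol)
Conditions: Pd(PPh3)4 (5 mol%), morpholine, THF, rt
Reagents that add atoms: none
Why: Tsuji–Trost deallylation, in which zerovalent palladium ionises the aryl allyl ether to a π-allyl complex that morpholine captures, so that only the syringyl phenol should be freed.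

Step 10
Reactants: 18 (S)-4-benzyloxazolidin-2-one
Product: 20 (S)-4-benzyl-3-(2-bromoacetyl)oxazolidin-2-one, via lithium oxazolidinide 19 (not isolated)
Conditions: n-BuLi, THF, −78 °C; then BrCH2COBr, −78 °C
Reagents that add atoms: bromoacetyl bromide, BrCC(Br)=O
Why: N-acylation of the lithiated oxazolidinone, which should take place at the acyl bromide far faster than at the alkyl bromide at −78 °C.

Step 11
Reactants: 17 guaiacyl O-benzyl medioresinol; 20 (S)-4-benzyl-3-(2-bromoacetyl)oxazolidin-2-one
Product: 21 (S)-4-benzyl-3-[2-[4-[(1R,2S,5R,6S)-6-[4-(benzyloxy)-3-methoxyphenyl]-3,7-dioxabicyclo[3.3.0]octan-2-yl]-2,6-dimethoxyphenoxy]acetyl]oxazolidin-2-one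
Conditions: K2CO3, MeCN, rt
Reagents that add atoms: none
Why: Williamson etherification in which the 2,6-dimethoxyphenoxide should displace bromide from the carbonyl-activated primary carbon (SN2), the same kind of alkylation that builds aryl ethers from phenacyl bromides.

Step 12
Reactants: 21 aryloxyacetyl imide; 22 4-(benzyloxy)-3-methoxybenzaldehyde
Product: 24 syn-aldol imide with (2S,3R)-2-aryloxy-3-[4-(benzyloxy)-3-methoxyphenyl]-3-hydroxypropanoyl chain on the (S)-4-benzyloxazolidin-2-one, via boron enolate 23 (not isolated)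
Conditions: Bu2BOTf, i-Pr2NEt, CH2Cl2, −78 → 0 °C; then 22, −78 → 0 °C; pH 7 buffer, MeOH, H2O2
Reagents that add atoms: none
Why: Evans syn-aldol reaction, in which the Z-dibutylboron enolate reacts through a Zimmerman–Traxler chair on the face away from the benzyl group of the (S)-auxiliary, which should set the aryloxy carbon (2S) and the carbinol carbon (3R) in the threo arrangement.

Step 13
Reactants: 24 syn-aldol imide
Product: 25 (2S,3S)-3-(4-nitrobenzoyloxy) imide (benzylic carbon inverted)
Conditions: 4-O2NC6H4CO2H, PPh3, DIAD, THF, 0 °C → rt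
Reagents that add atoms: 4-nitrobenzoic acid, OC(=O)c1ccc(cc1)[N+](=O)[O-]
Why: Mitsunobu reaction, in which SN2 displacement of the oxyphosphonium by the carboxylate should invert the benzylic carbinol carbon (3R to 3S) and so turn the threo aldol into the erythro series.

Step 14
Reactants: 25 (2S,3S)-3-(4-nitrobenzoyloxy) imide
Product: 26 di-O-benzyl hedyotol C, with (1S,2R)-1-[4-(benzyloxy)-3-methoxyphenyl]-1,3-dihydroxypropan-2-yl ether on the syringyl oxygen
Conditions: LiBH4, THF–MeOH, 0 °C → rt
Reagents that add atoms: none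
Why: borohydride reduction of the imide carbonyl to the primary alcohol with release of the auxiliary, together with reductive cleavage of the nitrobenzoate, touches no stereocentre and should give the erythro diol.

Step 15
Reactants: 26 di-O-benzyl hedyotol C
Product: 27 hedyotol C
Conditions: H2 (1 atm), Pd/C, EtOAc–MeOH, rt
Reagents that add atoms: none
Why: hydrogenolysis of the two aryl benzyl ethers, which under neutral conditions should be cleaved much faster than the benzylic C–O bonds of the furofuran and of the side-chain alcohol.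

**Compound list**

1 | syringaldehyde | COc1cc(C=O)cc(OC)c1O | starting material
2 | 4-(allyloxy)-3,5-dimethoxybenzaldehyde | COc1cc(C=O)cc(OC)c1OCC=C | intermediate
3 | (E)-3-[4-(allyloxy)-3,5-dimethoxyphenyl]prop-2-enal | COc1cc(/C=C/C=O)cc(OC)c1OCC=C | intermediate
4 | dimethyl 2-bromomalonate | COC(=O)C(Br)C(=O)OC | starting material
5 | dimethyl (2R,3S)-2-formyl-3-[4-(allyloxy)-3,5-dimethoxyphenyl]cyclopropane-1,1-dicarboxylate | COC(=O)C1(C(=O)OC)[C@H](C=O)[C@H]1c1cc(OC)c(OCC=C)c(OC)c1 | intermediate
6 | dimethyl (2R,3S)-2-(hydroxymethyl)-3-[4-(allyloxy)-3,5-dimethoxyphenyl]cyclopropane-1,1-dicarboxylate | COC(=O)C1(C(=O)OC)[C@H](CO)[C@H]1c1cc(OC)c(OCC=C)c(OC)c1 | intermediate (not isolated)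
7 | methyl (1S,5R,6S)-6-[4-(allyloxy)-3,5-dimethoxyphenyl]-2-oxo-3-oxabicyclo[3.1.0]hexane-1-carboxylate | COC(=O)[C@@]12C(=O)OC[C@@H]1[C@H]2c1cc(OC)c(OCC=C)c(OC)c1 | intermediate
8 | iodomagnesium enolate of methyl (4R)-4-[(R)-[4-(allyloxy)-3,5-dimethoxyphenyl](iodo)methyl]-2-oxooxolane-3-carboxylate | COC(=O)C1=C(O[Mg]I)OC[C@@H]1[C@@H](I)c1cc(OC)c(OCC=C)c(OC)c1 | intermediate (not isolated)
9 | iodomagnesium alkoxide of methyl (3R,4R)-3-(hydroxymethyl)-4-[(R)-[4-(allyloxy)-3,5-dimethoxyphenyl](iodo)methyl]-2-oxooxolane-3-carboxylate | O=C1OC[C@H]([C@@H](I)c2cc(OC)c(OCC=C)c(OC)c2)[C@]1(C(=O)OC)CO[Mg]I | intermediate (not isolated)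
10 | methyl (1R,5R,6S)-6-[4-(allyloxy)-3,5-dimethoxyphenyl]-2-oxo-3,7-dioxabicyclo[3.3.0]octane-1-carboxylate | O=C1OC[C@H]2[C@]1(C(=O)OC)CO[C@@H]2c1cc(OC)c(OCC=C)c(OC)c1 | intermediate
11 | (1R,5R,6S)-6-[4-(allyloxy)-3,5-dimethoxyphenyl]-3,7-dioxabicyclo[3.3.0]octan-2-one | O=C1OC[C@H]2[C@@H]1CO[C@@H]2c1cc(OC)c(OCC=C)c(OC)c1 | intermediate
12 | 1-(benzyloxy)-4-bromo-2-methoxybenzene | COc1cc(Br)ccc1OCc1ccccc1 | starting material
13 | [4-(benzyloxy)-3-methoxyphenyl]lithium | [Li]c1ccc(OCc2ccccc2)c(OC)c1 | intermediate (not isolated)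
14 | lithium alkoxide of [(3R,4R,5S)-5-[4-(allyloxy)-3,5-dimethoxyphenyl]-4-(hydroxymethyl)oxolan-3-yl][4-(benzyloxy)-3-methoxyphenyl]methanone | O=C(c1ccc(OCc2ccccc2)c(OC)c1)[C@H]1CO[C@H](c2cc(OC)c(OCC=C)c(OC)c2)[C@H]1CO[Li] | intermediate (not isolated)
15 | [(3R,4R,5S)-5-[4-(allyloxy)-3,5-dimethoxyphenyl]-4-(hydroxymethyl)oxolan-3-yl][4-(benzyloxy)-3-methoxyphenyl]methanol, both carbinol epimers | OC(c1ccc(OCc2ccccc2)c(OC)c1)[C@H]1CO[C@H](c2cc(OC)c(OCC=C)c(OC)c2)[C@H]1CO | intermediate
16 | (1R,2S,5R,6S)-6-[4-(allyloxy)-3,5-dimethoxyphenyl]-2-[4-(benzyloxy)-3-methoxyphenyl]-3,7-dioxabicyclo[3.3.0]octane | COc1cc([C@H]2OC[C@H]3[C@@H]2CO[C@@H]3c2cc(OC)c(OCC=C)c(OC)c2)ccc1OCc1ccccc1 | intermediate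
17 | 4-[(1R,2S,5R,6S)-6-[4-(benzyloxy)-3-methoxyphenyl]-3,7-dioxabicyclo[3.3.0]octan-2-yl]-2,6-dimethoxyphenol | COc1cc([C@H]2OC[C@H]3[C@@H]2CO[C@@H]3c2cc(OC)c(O)c(OC)c2)ccc1OCc1ccccc1 | intermediate
18 | (S)-4-benzyloxazolidin-2-one | O=C1N[C@@H](Cc2ccccc2)CO1 | starting material
19 | lithium salt of (S)-4-benzyloxazolidin-2-one | O=C1N([Li])[C@@H](Cc2ccccc2)CO1 | intermediate (not isolated)
20 | (S)-4-benzyl-3-(2-bromoacetyl)oxazolidin-2-one | O=C1OC[C@H](Cc2ccccc2)N1C(=O)CBr | intermediate
21 | (S)-4-benzyl-3-[2-[4-[(1R,2S,5R,6S)-6-[4-(benzyloxy)-3-methoxyphenyl]-3,7-dioxabicyclo[3.3.0]octan-2-yl]-2,6-dimethoxyphenoxy]acetyl]oxazolidin-2-one | COc1cc([C@H]2OC[C@H]3[C@@H]2CO[C@@H]3c2cc(OC)c(OCC(=O)N3[C@@H](Cc4ccccc4)COC3=O)c(OC)c2)ccc1OCc1ccccc1 | intermediate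
22 | 4-(benzyloxy)-3-methoxybenzaldehyde | COc1cc(C=O)ccc1OCc1ccccc1 | starting material
23 | (Z)-dibutylboron enolate of 21 | COc1cc([C@H]2OC[C@H]3[C@@H]2CO[C@@H]3c2cc(OC)c(O/C=C(\OB(CCCC)CCCC)N3[C@@H](Cc4ccccc4)COC3=O)c(OC)c2)ccc1OCc1ccccc1 | intermediate (not isolated)
24 | syn-aldol imide, (2S,3R)-2-aryloxy-3-[4-(benzyloxy)-3-methoxyphenyl]-3-hydroxypropanoyl on (S)-4-benzyloxazolidin-2-one | COc1cc([C@H]2OC[C@H]3[C@@H]2CO[C@@H]3c2cc(OC)c(O[C@H](C(=O)N3[C@@H](Cc4ccccc4)COC3=O)[C@H](O)c3ccc(OCc4ccccc4)c(OC)c3)c(OC)c2)ccc1OCc1ccccc1 | intermediate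
25 | (2S,3S)-3-(4-nitrobenzoyloxy) imide | COc1cc([C@H]2OC[C@H]3[C@@H]2CO[C@@H]3c2cc(OC)c(O[C@H](C(=O)N3[C@@H](Cc4ccccc4)COC3=O)[C@@H](OC(=O)c3ccc(cc3)[N+](=O)[O-])c3ccc(OCc4ccccc4)c(OC)c3)c(OC)c2)ccc1OCc1ccccc1 | intermediate
26 | di-O-benzyl hedyotol C | COc1cc([C@H]2OC[C@H]3[C@@H]2CO[C@@H]3c2cc(OC)c(O[C@H](CO)[C@@H](O)c3ccc(OCc4ccccc4)c(OC)c3)c(OC)c2)ccc1OCc1ccccc1 | intermediate
27 | hedyotol C | COc1cc([C@H]2OC[C@H]3[C@@H]2CO[C@@H]3c2cc(OC)c(O[C@H](CO)[C@@H](O)c3ccc(O)c(OC)c3)c(OC)c2)ccc1O | target

**Step count and risks**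

Total step count: 15. Longest linear sequence: 14 steps (steps 1–9 and 11–15; step 10 prepares reagent 20).

Steps most likely to fail:

1. Step 5 (Proposed new method). What may go wrong: elimination of HI from the ring-opened benzylic iodide, or C–O bond formation at C6 before C–C bond formation at C1, which would lead to the endo-aryl epimer. The fallback sets out from 7 and returns at 10, making the same two bonds one at a time by known reactions. Lewis-acid methanolysis of the donor–acceptor cyclopropane (Sc(OTf)3, MeOH) should give the benzylic methyl ether lactone F1. Hydroxymethylation of its malonate-type C–H (aqueous CH2O, K2CO3) should give the hydroxymethyl lactone F2. Acid-catalysed SN1 etherification (camphor-10-sulfonic acid, CH2Cl2) should then ionise the benzylic methyl ether and let the cis hydroxymethyl group capture the cation to give 10; the trans epimer of F2 is returned through base-mediated retro-aldol equilibration.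

2. Step 8. What may go wrong: poor facial selectivity in the cationic ring closure, or acid-induced ionisation of the C6–O7 bond with epimerisation at C6. The fallback sets out from 11 and returns at 16, replacing the SN1 closure by reagent-controlled reduction and an SN2 closure that leaves the benzylic carbon untouched. Addition of 13 to 11 with a cold quench should give the hydroxy ketone F3. Corey–Bakshi–Shibata reduction (2-methyl-CBS-oxazaborolidine, BH3·SMe2), where the catalyst enantiomer is chosen for the required ketone face, should give the single (S)-carbinol diol F4. Selective sulfonylation of the primary hydroxyl (TsCl, pyridine, 0 °C) should give the primary tosylate F5, and NaH in THF should close the ring by attack of the benzylic alkoxide on C4 to give 16.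

3. Step 13. What may go wrong: β-elimination across the activated β-hydroxy imide, or ionisation of the electron-rich benzylic oxyphosphonium with loss of stereospecificity. The fallback sets out from 24 and returns at 26, replacing the inversion by an oxidation–reduction sequence. LiBH4 should remove the auxiliary to give the threo diol F6. TBSCl and imidazole should protect the primary hydroxyl to give the silyl ether F7. Dess–Martin periodinane should give the aryl ketone F8. Zn(BH4)2, chelated between the carbonyl and the aryloxy oxygen, should give the erythro alcohol F9. TBAF should then give 26.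

Further compounds

F1 | step 5 | methyl (4R)-4-[[4-(allyloxy)-3,5-dimethoxyphenyl](methoxy)methyl]-2-oxooxolane-3-carboxylate, epimers at C3 and at the benzylic carbon | COC(=O)C1C(=O)OC[C@@H]1C(OC)c1cc(OC)c(OCC=C)c(OC)c1
F2 | step 5 | methyl (4R)-3-(hydroxymethyl)-4-[[4-(allyloxy)-3,5-dimethoxyphenyl](methoxy)methyl]-2-oxooxolane-3-carboxylate, epimers at C3 and at the benzylic carbon | COC(=O)C1(CO)C(=O)OC[C@@H]1C(OC)c1cc(OC)c(OCC=C)c(OC)c1
F3 | step 8 | [(3R,4R,5S)-5-[4-(allyloxy)-3,5-dimethoxyphenyl]-4-(hydroxymethyl)oxolan-3-yl][4-(benzyloxy)-3-methoxyphenyl]methanone | O=C(c1ccc(OCc2ccccc2)c(OC)c1)[C@H]1CO[C@H](c2cc(OC)c(OCC=C)c(OC)c2)[C@H]1CO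
F4 | step 8 | (S)-[(3R,4R,5S)-5-[4-(allyloxy)-3,5-dimethoxyphenyl]-4-(hydroxymethyl)oxolan-3-yl][4-(benzyloxy)-3-methoxyphenyl]methanol | O[C@H](c1ccc(OCc2ccccc2)c(OC)c1)[C@H]1CO[C@H](c2cc(OC)c(OCC=C)c(OC)c2)[C@H]1CO
F5 | step 8 | primary 4-methylbenzenesulfonate of F4 | O[C@H](c1ccc(OCc2ccccc2)c(OC)c1)[C@H]1CO[C@H](c2cc(OC)c(OCC=C)c(OC)c2)[C@H]1COS(=O)(=O)c1ccc(C)cc1
F6 | step 13 | threo (1R,2R) diol, the C7'' epimer of 26 | COc1cc([C@H]2OC[C@H]3[C@@H]2CO[C@@H]3c2cc(OC)c(O[C@H](CO)[C@H](O)c3ccc(OCc4ccccc4)c(OC)c3)c(OC)c2)ccc1OCc1ccccc1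
F7 | step 13 | primary tert-butyldimethylsilyl ether of F6 | COc1cc([C@H]2OC[C@H]3[C@@H]2CO[C@@H]3c2cc(OC)c(O[C@H](CO[Si](C)(C)C(C)(C)C)[C@H](O)c3ccc(OCc4ccccc4)c(OC)c3)c(OC)c2)ccc1OCc1ccccc1
F8 | step 13 | (R)-2-aryloxy-3-silyloxy-1-[4-(benzyloxy)-3-methoxyphenyl]propan-1-one | COc1cc([C@H]2OC[C@H]3[C@@H]2CO[C@@H]3c2cc(OC)c(O[C@H](CO[Si](C)(C)C(C)(C)C)C(=O)c3ccc(OCc4ccccc4)c(OC)c3)c(OC)c2)ccc1OCc1ccccc1
F9 | step 13 | erythro (1S,2R) alcohol, the primary tert-butyldimethylsilyl ether of 26 | COc1cc([C@H]2OC[C@H]3[C@@H]2CO[C@@H]3c2cc(OC)c(O[C@H](CO[Si](C)(C)C(C)(C)C)[C@@H](O)c3ccc(OCc4ccccc4)c(OC)c3)c(OC)c2)ccc1OCc1ccccc1
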